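## The problem

Target 21 is a linear trimer of acylphloroglucinols: three benzene rings (A, B and C), each with hydroxyl groups on three alternating carbons and one butanoyl group, rings A and C each with a C-methyl group as well, joined A–B and B–C by two CH2 bridges. All eighteen ring carbons are substituted and there is no stereocentre, so the task is purely constitutional: which carbon of which ring carries which group, and the ring order. The bridges are the delicate element, because a diarylmethane between two phloroglucinol nuclei is cleaved by acid (ipso protonation and loss of a stabilised benzyl cation) and can redistribute under base, and making a bridge by electrophilic substitution on such rings invites over-alkylation and attack on the wrong ring. The free nonaphenol is sensitive to air and base, so the hydroxyl groups have to stay masked as ethers until the last step, and each ketone is best introduced where its ring offers a single possible site. The opening for a different approach lies in ring B: its two bridge-bearing carbons are separated by exactly one oxygen-bearing carbon, and its other three carbons are C–O, C–acyl and C–O. A vinylketene with an arylmethyl group on its ketene carbon and an oxygen on the next carbon, joined to an alkynyl ether ArCH2–C≡C–OR, reproduces this alternation, so ring B can be built between two bridges that already exist. The one ring B carbon that this leaves as C–H lies between two oxygens and is where the third butanoyl group belongs.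

## Retrosynthesis

**21 to 20.** The eight O–alkyl bonds (six O–methyl on rings A and C, two O–ethyl on ring B) are cut last. Triketone 20 carries all carbons of 21, and its ketones temper the rings against acid, so the polyphenol is exposed only once. The forward step asks for complete cleavage of eight aryl ethers by BBr3 without harm to the bridges; five of the ethers sit ortho to a ketone and are activated by chelation.

**20 to 19 and 2.** One aryl–C(=O) bond, on ring B, is cut. Phenol 19 has a single unsubstituted aromatic carbon in the whole molecule, flanked by the hydroxyl and an ethoxy group, so acylation with butanoyl chloride 2 has no choice of site. Rings A and C already carry their ketones, which makes them poorer targets for ipso attack than acyl-free rings would be. Acylating all three rings at this stage was set aside, since it would put three Friedel–Crafts events on a trimer whose bridges are acid-labile.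

**19 to 11 and 14 (key disconnection).** Three ring B bonds are cut: C(OH)–C(bridge), C(OEt)–C(bridge) and C(OH)–C(H). This divides ring B into a two-carbon piece, ynol ether 11, and a four-carbon piece, cyclobutenone 14, each already carrying one arylmethyl arm. Cutting a bridge instead (aryl–CH2) would return to electrophilic bridge formation on an electron-rich ring. The forward reaction is a thermal cascade through intermediates 15 to 18; it needs one sense of ketene–alkyne union, which the polarity of the ynol ether provides.

**14 to 11 and ketene 13.** The C1–C2 and C3–C4 bonds of the cyclobutenone are cut, a (2+2) cycloaddition in the forward sense. Both partners of the key step thus come from the single ynol ether 11. Ketene 13 is taken as a gas from pyrolysis of acetone 12.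

**11 to 7 and 8.** The CH2–C(sp) bond is cut, giving benzylic chloride 7 and ethoxyacetylene 8. Because 7 carries an enolisable ketone, the acetylide is used as its zinc derivative 10 (from lithium salt 9) in a palladium-catalysed coupling and not as the basic lithium reagent. This is the only C–C bond made at a benzylic carbon in the route, and it is made with a carbon nucleophile, not with an arene.

**7 to 5.** No C–C bond is cut: chloride 7 is traced to alcohol 6 and aldehyde 5. The forward reduction must take the aldehyde and spare the hindered ketone.

**5 to 3.** The aryl–CHO bond is cut (through α-chloro ether 4). Formylation is preferred to direct halomethylation because its product is not an alkylating agent, so no diarylmethane can form from it and unreacted 3.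

**3 to 1 and 2.** The aryl–C(=O) bond of the outer rings is cut at the monomer stage. 2,4,6-Trimethoxytoluene 1 has two equivalent free carbons, so one ketone results. The acyl group then accompanies the monomer into both halves of the key step, so each outer ring is acylated once, before any bridge exists.

## Roads not taken

**Alternative 1:** Only two ring B bonds are cut, those flanking the acyl-bearing and one oxygen-bearing carbon. In the forward sense the 3,5-bis(arylmethyl)-4,6-dimethoxy-2-pyranone A2 and the push–pull ynone A3 would undergo (4+2) cycloaddition and lose CO2 to give the fully substituted ring B compound A1.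
- Merits: all six ring B substituents and all three butanoyl groups are in place after the key step, so only ether cleavage remains. There is no Friedel–Crafts reaction at all on a bridged trimer, and in this respect the road is better than the chosen one.
- Weak points: A2 is a tetrasubstituted, electron-rich pyranone with two ketone-bearing aryl arms. Its preparation needs several steps, including an O-methylation whose site (2-pyranone or 4-pyranone ether) is uncertain. The cycloaddition must form two bonds to fully substituted diene termini with an alkyne whose acceptor strength is lowered by its ethoxy group, so forcing temperatures are to be expected. Nine ethers instead of eight must be cleaved.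
- Comparison: the chosen plan draws both partners from one ynol ether, 11, in at most one further step, and its regiochemistry follows from a well-understood polarity match. Against the merit of A1 it sets a single late acylation at the only free carbon of 19.

**Alternative 2:** One ring B bond is cut, between the butanoyl-bearing carbon and a neighbouring C–OH carbon. In the forward sense the triketo ester A5 would close with Mg(OMe)2 by an intramolecular Claisen condensation to A4.
- Merits: the closure is biomimetic and gives ring B with its butanoyl group and three free hydroxyls, so ring B needs no protecting groups and only six methyl ethers remain. Here it is more economical than the chosen plan.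
- Weak points: A5 has to be assembled by two C-benzylations of a polycarbonyl chain with the benzylic chloride A6, against O-alkylation, double alkylation and alkylation at the wrong methylene. A5 is a mixture of tautomers and diastereomers. Lactonisation to a pyranone and aldol closure compete with the Claisen mode. The outer rings of A4 would then have to be acylated beside a free acylphloroglucinol ring.
- Comparison: the chosen plan forms three ring bonds at once from two stable, defined partners, and its outer rings arrive already acylated.

**Alternative 3:** No ring is made. The three aryl–acyl bonds of the nonamethyl ether A7 are cut back to the acyl-free trimer A8, which would come from twofold benzylation of 1,3,5-trimethoxybenzene A9 with chloride A6.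
- Merits: this is the shortest road (about five steps), all ethers are methyl, and ring B raises no regiochemical question because A9 is symmetric.
- Weak points: the difficulty moves into making A8. Benzylation must stop at two of three equivalent positions, and the free carbon of each incoming aryl group is as nucleophilic as A9 itself, so chains with the wrong ring order can form. The bridges are exposed to the acid that forms them, and then again to three Friedel–Crafts acylations on rings that are all still electron-rich.
- Comparison: if the bis-benzylation could be controlled, this road would be clearly shorter and cheaper than the chosen one. The chosen plan fixes the number and position of the bridges by construction, not by statistics, never exposes a bridge to bridge-forming conditions, and confines late acylation to one event on ring B (step 8).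

Key step: step 7

Assumption: ketene is supplied as a gas from a separate acetone-pyrolysis generator, so acetone 12 is counted as the source of two ring B carbons; ethoxyacetylene 8 is used as its commercial solution in hexanes.

## Route

Step 1
Reactants: 1 2,4,6-trimethoxytoluene; 2 butanoyl chloride
Product: 3 1-(2,4,6-trimethoxy-3-methylphenyl)butan-1-one
Conditions: 2 (1.05 equiv), TiCl4 (1.1 equiv), CH2Cl2, −20 → 0 °C
Reagents that add atoms: none
Why: Friedel–Crafts acylation; the two free ring carbons of 1 are equivalent and each lies between two methoxy groups, so a single ketone results, and the acyl group deactivates the ring against a second acylation. The low temperature should spare the methyl ethers ortho to the new carbonyl.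

Step 2
Reactants: 3 1-(2,4,6-trimethoxy-3-methylphenyl)butan-1-one
Product: 5 3-butanoyl-2,4,6-trimethoxy-5-methylbenzaldehyde, via α-chloro ether 4 (not isolated)
Conditions: Cl2CHOMe, TiCl4, CH2Cl2, −78 → 0 °C; then ice-water
Reagents that add atoms: dichloromethyl methyl ether, COC(Cl)Cl; water, O
Why: Rieche formylation; the last free ring carbon, still flanked by two methoxy groups, takes up the chloro(methoxy)carbenium ion to give 4, which water hydrolyses to the aldehyde. A POCl3–DMF formylation was avoided because that reagent can also attack an enolisable aryl ketone.

Step 3
Reactants: 5 3-butanoyl-2,4,6-trimethoxy-5-methylbenzaldehyde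
Product: 6 1-[3-(hydroxymethyl)-2,4,6-trimethoxy-5-methylphenyl]butan-1-one
Conditions: NaBH4 (0.5 equiv), THF–MeOH, −40 °C
Reagents that add atoms: none
Why: Chemoselective hydride reduction; an aldehyde is reduced far faster than a ketone, and this ketone is a di-ortho-substituted aryl propyl ketone, so limited NaBH4 at low temperature should touch only the formyl group.

Step 4
Reactants: 6 1-[3-(hydroxymethyl)-2,4,6-trimethoxy-5-methylphenyl]butan-1-one
Product: 7 1-[3-(chloromethyl)-2,4,6-trimethoxy-5-methylphenyl]butan-1-one
Conditions: MsCl, i-Pr2NEt, CH2Cl2, −20 → 0 °C; cold aq. NaHCO3 wash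
Reagents that add atoms: methanesulfonyl chloride, CS(Cl)(=O)=O
Why: Sulfonylation of the benzylic alcohol and displacement by chloride in the same flask, the usual non-acidic route to electron-rich benzyl chlorides. The ring of 7 is fully substituted and carries a ketone, so the chloride has no free ring carbon of its own kind to alkylate and should be stable enough to handle.

Step 5
Reactants: 7 1-[3-(chloromethyl)-2,4,6-trimethoxy-5-methylphenyl]butan-1-one; 8 ethoxyacetylene
Product: 11 1-[3-(3-ethoxyprop-2-yn-1-yl)-2,4,6-trimethoxy-5-methylphenyl]butan-1-one, via lithium ethoxyacetylide 9 (not isolated), via ethoxyethynylzinc chloride 10 (not isolated)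
Conditions: 8 (1.5 equiv), n-BuLi, THF, −78 °C; ZnCl2, −78 → 0 °C; then 7, PdCl2(DPEphos) (3 mol%), 0 °C → rt; chromatography on Et3N-washed silica
Reagents that add atoms: none
Why: Negishi coupling of an alkynylzinc halide with a benzylic chloride; the divalent palladium precatalyst (DPEphos = bis[2-(diphenylphosphino)phenyl] ether) is reduced by the zinc acetylide to zerovalent palladium, which inserts into the benzylic C–Cl bond, and alkynyl transfer from zinc followed by reductive elimination forms the CH2–C(sp) bond. Zinc acetylide 10, unlike lithium acetylide 9, should neither add to nor enolise the aryl ketone.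

Step 6
Reactants: 11 1-[3-(3-ethoxyprop-2-yn-1-yl)-2,4,6-trimethoxy-5-methylphenyl]butan-1-one; 12 acetone
Product: 14 2-[(3-butanoyl-2,4,6-trimethoxy-5-methylphenyl)methyl]-3-ethoxycyclobut-2-en-1-one, via ketene 13 (not isolated)
Conditions: ketene gas (pyrolysis of 12, ketene lamp) passed into 11, CH2Cl2, 0 °C → rt
Reagents that add atoms: none
Why: Thermal (2+2) cycloaddition of ketene with an alkynyl ether, the classical route to 3-alkoxycyclobutenones; the alkyne carbon remote from oxygen bonds to the ketene carbonyl carbon, which places the arylmethyl group on C2 and the ethoxy group on C3. The hindered aryl ketone does not react with ketene without a catalyst.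

Step 7
Reactants: 11 1-[3-(3-ethoxyprop-2-yn-1-yl)-2,4,6-trimethoxy-5-methylphenyl]butan-1-one; 14 2-[(3-butanoyl-2,4,6-trimethoxy-5-methylphenyl)methyl]-3-ethoxycyclobut-2-en-1-one
Product: 19 2,4-bis[(3-butanoyl-2,4,6-trimethoxy-5-methylphenyl)methyl]-3,5-diethoxyphenol, via vinylketene 15 (not isolated), via vinylcyclobutenone 16 (not isolated), via dienylketene 17 (not isolated), via cyclohexadienone 18 (not isolated)
Conditions: 11 (1.3 equiv), toluene, 80 → 100 °C, sealed tube
Reagents that add atoms: none
Why: On heating, cyclobutenone 14 should undergo reversible 4π electrocyclic opening of its C1–C4 bond to vinylketene 15, which carries one arylmethyl arm on the ketene carbon. Ynol ether 11 then adds across the ketene C=C bond in a (2+2) cycloaddition: its arylmethyl-bearing carbon bonds to the ketene carbonyl carbon and its ethoxy-bearing carbon to the arylmethyl-bearing ketene carbon, giving 4-vinylcyclobutenone 16. A second 4π opening gives dienylketene 17, which closes ring B by thermal disrotatory 6π electrocyclisation between the ketene carbonyl carbon and the terminal CH2 to give cyclohexadienone 18, and tautomerisation gives phenol 19. This is the Danheiser benzannulation of a cyclobutenone with an alkynyl ether, applied here to a 3-alkoxycyclobutenone so that ring B emerges as a phloroglucinol diether. No stereocentre is formed in the product, and the single stereocentre of 16 is lost on ring opening. The selectivity needed is the head-to-tail sense of the ketene–alkyne union, which is secured by the polarity of 11 (carbon remote from oxygen nucleophilic) against the electrophilic ketene carbonyl carbon; oxygen and carbon substituents therefore alternate around ring B. The temperature is held at or below 100 °C, under the range in which ethyl alkynyl ethers fragment by a retro-ene path. The acylated trimethoxyaryl rings are spectators: they have no free ring carbon, and their hindered ketones do not react with ketenes or ynol ethers without a Lewis acid.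

Step 8
Reactants: 19 2,4-bis[(3-butanoyl-2,4,6-trimethoxy-5-methylphenyl)methyl]-3,5-diethoxyphenol; 2 butanoyl chloride
Product: 20 1-[3,5-bis[(3-butanoyl-2,4,6-trimethoxy-5-methylphenyl)methyl]-2,4-diethoxy-6-hydroxyphenyl]butan-1-one
Conditions: 2 (1.5 equiv), TiCl4 (4 equiv), CH2Cl2, −20 → 0 °C
Reagents that add atoms: none
Why: Friedel–Crafts acylation of the ring B phenol as its titanium phenoxide (direct ortho acylation, or O-acylation and Fries shift to the same carbon); this is the only unsubstituted aromatic carbon in 19, and rings A and C are fully substituted and deactivated by their ketones, so neither site selectivity nor over-acylation arises. Partial loss of the ethyl group ortho to the new ketone would be harmless, because all ethers are cleaved in step 9.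

Step 9
Reactants: 20 1-[3,5-bis[(3-butanoyl-2,4,6-trimethoxy-5-methylphenyl)methyl]-2,4-diethoxy-6-hydroxyphenyl]butan-1-one
Product: 21 1-[3,5-bis[(3-butanoyl-2,4,6-trihydroxy-5-methylphenyl)methyl]-2,4,6-trihydroxyphenyl]butan-1-one
Conditions: BBr3 (excess), CH2Cl2, −78 °C → rt; then H2O, degassed work-up
Reagents that add atoms: none
Why: Cleavage of aryl alkyl ethers with BBr3; the five ethers ortho to a ketone should go first through chelation, the three doubly ortho-substituted ethers para to the ketones follow at room temperature, and water hydrolyses the aryl borates to the nonaphenol.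

## Compound list

1 | 2,4,6-trimethoxytoluene | Cc1c(OC)cc(OC)cc1OC | starting material
2 | butanoyl chloride | CCCC(Cl)=O | starting material
3 | 1-(2,4,6-trimethoxy-3-methylphenyl)butan-1-one | CCCC(=O)c1c(OC)cc(OC)c(C)c1OC | intermediate
4 | 1-[3-[chloro(methoxy)methyl]-2,4,6-trimethoxy-5-methylphenyl]butan-1-one (racemic) | COC(Cl)c1c(OC)c(C(=O)CCC)c(OC)c(C)c1OC | intermediate (not isolated)
5 | 3-butanoyl-2,4,6-trimethoxy-5-methylbenzaldehyde | O=Cc1c(OC)c(C(=O)CCC)c(OC)c(C)c1OC | intermediate
6 | 1-[3-(hydroxymethyl)-2,4,6-trimethoxy-5-methylphenyl]butan-1-one | OCc1c(OC)c(C(=O)CCC)c(OC)c(C)c1OC | intermediate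
7 | 1-[3-(chloromethyl)-2,4,6-trimethoxy-5-methylphenyl]butan-1-one | ClCc1c(OC)c(C(=O)CCC)c(OC)c(C)c1OC | intermediate
8 | ethoxyacetylene | C#COCC | starting material
9 | lithium ethoxyacetylide | [Li]C#COCC | intermediate (not isolated)
10 | ethoxyethynylzinc chloride | CCOC#C[Zn]Cl | intermediate (not isolated)
11 | 1-[3-(3-ethoxyprop-2-yn-1-yl)-2,4,6-trimethoxy-5-methylphenyl]butan-1-one | CCOC#CCc1c(OC)c(C(=O)CCC)c(OC)c(C)c1OC | intermediate
12 | acetone | CC(C)=O | starting material
13 | ketene | C=C=O | intermediate (not isolated)
14 | 2-[(3-butanoyl-2,4,6-trimethoxy-5-methylphenyl)methyl]-3-ethoxycyclobut-2-en-1-one | CCOC1=C(Cc2c(OC)c(C(=O)CCC)c(OC)c(C)c2OC)C(=O)C1 | intermediate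
15 | 2-[(3-butanoyl-2,4,6-trimethoxy-5-methylphenyl)methyl]-3-ethoxybuta-1,3-dien-1-one | O=C=C(Cc1c(OC)c(C(=O)CCC)c(OC)c(C)c1OC)C(OCC)=C | intermediate (not isolated)
16 | 2,4-bis[(3-butanoyl-2,4,6-trimethoxy-5-methylphenyl)methyl]-3-ethoxy-4-(1-ethoxyethenyl)cyclobut-2-en-1-one (racemic) | O=C1C(Cc2c(OC)c(C(=O)CCC)c(OC)c(C)c2OC)=C(OCC)C1(Cc3c(OC)c(C(=O)CCC)c(OC)c(C)c3OC)C(OCC)=C | intermediate (not isolated)
17 | (3E)-2,4-bis[(3-butanoyl-2,4,6-trimethoxy-5-methylphenyl)methyl]-3,5-diethoxyhexa-1,3,5-trien-1-one | O=C=C(Cc1c(OC)c(C(=O)CCC)c(OC)c(C)c1OC)/C(OCC)=C(\C(OCC)=C)Cc1c(OC)c(C(=O)CCC)c(OC)c(C)c1OC | intermediate (not isolated)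
18 | 2,4-bis[(3-butanoyl-2,4,6-trimethoxy-5-methylphenyl)methyl]-3,5-diethoxycyclohexa-2,4-dien-1-one | O=C1CC(OCC)=C(Cc2c(OC)c(C(=O)CCC)c(OC)c(C)c2OC)C(OCC)=C1Cc3c(OC)c(C(=O)CCC)c(OC)c(C)c3OC | intermediate (not isolated)
19 | 2,4-bis[(3-butanoyl-2,4,6-trimethoxy-5-methylphenyl)methyl]-3,5-diethoxyphenol | CCOc1cc(O)c(Cc2c(OC)c(C(=O)CCC)c(OC)c(C)c2OC)c(OCC)c1Cc3c(OC)c(C(=O)CCC)c(OC)c(C)c3OC | intermediate
20 | 1-[3,5-bis[(3-butanoyl-2,4,6-trimethoxy-5-methylphenyl)methyl]-2,4-diethoxy-6-hydroxyphenyl]butan-1-one | CCCC(=O)c1c(O)c(Cc2c(OC)c(C(=O)CCC)c(OC)c(C)c2OC)c(OCC)c(Cc2c(OC)c(C(=O)CCC)c(OC)c(C)c2OC)c1OCC | intermediate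
21 | 1-[3,5-bis[(3-butanoyl-2,4,6-trihydroxy-5-methylphenyl)methyl]-2,4,6-trihydroxyphenyl]butan-1-one | CCCC(=O)c1c(O)c(C)c(O)c(Cc2c(O)c(Cc3c(O)c(C)c(O)c(C(=O)CCC)c3O)c(O)c(C(=O)CCC)c2O)c1O | target

## Step count and risks

Total steps: 9. Longest linear sequence: 9 steps (1 to 21; ynol ether 11 enters twice, in steps 6 and 7).

**Step 7 (key step).** The cyclobutenone is a vinylogous ester, and its first 4π opening may be too slow within the temperature window. Above that window the ynol ether can fragment by the retro-ene path, and the ketene so formed would be trapped in the wrong way. Acylation of the product phenol by the vinylketene and ketene dimerisation are further drains. Adding the ynol ether in portions is the first adjustment within the step. The fallback leaves the cycloaddition. It sets out from alcohol 6: twofold acid-catalysed Friedel–Crafts benzylation of 3,5-diethoxyphenol F1 (from phloroglucinol and ethanol with HCl) with 6 (2 equiv, catalytic TsOH, CH2Cl2) would return to the route at 19. Statistics favour the 2,4-pattern, but regioisomeric and over-benzylated material would have to be separated, and the regiocontrol of the main plan is given up.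

**Step 5.** Transmetallation to zinc may be incomplete, so that residual lithium acetylide attacks or enolises the ketone; the benzylic chloride may homocouple; and zinc salts may promote isomerisation of the product to an allenyl ether or its hydration on work-up. The fallback sets out from 7 and returns at 11 with a salt-free tin reagent. Lithium acetylide 9 and Bu3SnCl would give tributyl(ethoxyethynyl)stannane F2, which can be purified by distillation. Stille coupling of F2 with 7 under Pd(PPh3)4 catalysis in toluene at 60 °C would then give 11, zerovalent palladium taking up the chloride by oxidative addition in a non-polar medium free of base and Lewis acid.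

**Step 6.** Ketene dimerisation may outrun the cycloaddition, and traces of acid may hydrate the ynol ether. The fallback sets out from 11 and returns at 14: (2+2) cycloaddition with dichloroketene F3, generated in the flask from trichloroacetyl chloride and Zn–Cu couple in ether, would give 2-[(3-butanoyl-2,4,6-trimethoxy-5-methylphenyl)methyl]-4,4-dichloro-3-ethoxycyclobut-2-en-1-one F4 with the same regiochemistry. Reductive dechlorination with Zn, AcOH and TMEDA would then give 14.

**Step 8.** TiCl4 and the HCl it liberates may cleave or transfer a bridge through ipso protonation or ipso acylation of ring B, the one ring that is still free of a ketone, and the reaction may stop at the aryl ester if the Fries shift is slow. The fallback sets out from 19 and returns at 20 without a strong acid. Ortho-formylation of the magnesium phenoxide (MgCl2, Et3N, paraformaldehyde, MeCN) would give 3,5-bis[(3-butanoyl-2,4,6-trimethoxy-5-methylphenyl)methyl]-2,4-diethoxy-6-hydroxybenzaldehyde F5. Addition of n-PrMgBr at −78 °C would give 1-[3,5-bis[(3-butanoyl-2,4,6-trimethoxy-5-methylphenyl)methyl]-2,4-diethoxy-6-hydroxyphenyl]butan-1-ol F6; the di-ortho-substituted ketones of rings A and C should be too hindered to add the reagent at this temperature, and any enolisation of them is undone on work-up. Oxidation of the benzylic alcohol with MnO2 would give 20.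

**Step 9.** Ether cleavage may stop short at the three ethers para to the ketones while the ortho oxygens are held as boron chelates, and bridge migration becomes possible once the rings are free phenols in acid. The fallback sets out from 20 and returns at 21 by nucleophilic instead of electrophilic dealkylation: NaSEt in DMF at 110 °C attacks the alkyl carbons directly. Every ether oxygen of 20 is ortho or para to a ketone and therefore a good leaving group, and the basic medium excludes ipso protonation. The two ethyl ethers would react more slowly than the methyl ethers and would need prolonged heating. No new compound is made on this path.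

## Further compounds

F1 | step 7 | 3,5-diethoxyphenol | CCOc1cc(O)cc(OCC)c1
F2 | step 5 | tributyl(ethoxyethynyl)stannane | CCCC[Sn](CCCC)(CCCC)C#COCC
F3 | step 6 | dichloroketene | ClC(Cl)=C=O
F4 | step 6 | 2-[(3-butanoyl-2,4,6-trimethoxy-5-methylphenyl)methyl]-4,4-dichloro-3-ethoxycyclobut-2-en-1-one | CCOC1=C(Cc2c(OC)c(C(=O)CCC)c(OC)c(C)c2OC)C(=O)C1(Cl)Cl
F5 | step 8 | 3,5-bis[(3-butanoyl-2,4,6-trimethoxy-5-methylphenyl)methyl]-2,4-diethoxy-6-hydroxybenzaldehyde | O=Cc1c(O)c(Cc2c(OC)c(C(=O)CCC)c(OC)c(C)c2OC)c(OCC)c(Cc2c(OC)c(C(=O)CCC)c(OC)c(C)c2OC)c1OCC
F6 | step 8 | 1-[3,5-bis[(3-butanoyl-2,4,6-trimethoxy-5-methylphenyl)methyl]-2,4-diethoxy-6-hydroxyphenyl]butan-1-ol (racemic) | CCCC(O)c1c(O)c(Cc2c(OC)c(C(=O)CCC)c(OC)c(C)c2OC)c(OCC)c(Cc2c(OC)c(C(=O)CCC)c(OC)c(C)c2OC)c1OCC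
F0 | step 9 | none | none
A1 | alternative 1 | 1-[3,5-bis[(3-butanoyl-2,4,6-trimethoxy-5-methylphenyl)methyl]-2-ethoxy-4,6-dimethoxyphenyl]butan-1-one | CCCC(=O)c1c(OCC)c(Cc2c(OC)c(C)c(OC)c(C(=O)CCC)c2OC)c(OC)c(Cc2c(OC)c(C)c(OC)c(C(=O)CCC)c2OC)c1OC
A2 | alternative 1 | 3,5-bis[(3-butanoyl-2,4,6-trimethoxy-5-methylphenyl)methyl]-4,6-dimethoxy-2H-pyran-2-one | COC1=C(Cc2c(OC)c(C)c(OC)c(C(=O)CCC)c2OC)C(OC)=C(Cc2c(OC)c(C)c(OC)c(C(=O)CCC)c2OC)C(=O)O1
A3 | alternative 1 | 1-ethoxyhex-1-yn-3-one | CCCC(=O)C#COCC
A4 | alternative 2 | 1-[2,4,6-trihydroxy-3,5-bis[(2,4,6-trimethoxy-3-methylphenyl)methyl]phenyl]butan-1-one | CCCC(=O)c1c(O)c(Cc2c(OC)cc(OC)c(C)c2OC)c(O)c(Cc2c(OC)cc(OC)c(C)c2OC)c1O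
A5 | alternative 2 | methyl 3,5,7-trioxo-2,4-bis[(2,4,6-trimethoxy-3-methylphenyl)methyl]decanoate | CCCC(=O)CC(=O)C(Cc1c(OC)cc(OC)c(C)c1OC)C(=O)C(Cc1c(OC)cc(OC)c(C)c1OC)C(=O)OC
A6 | alternative 2 | 2-(chloromethyl)-1,3,5-trimethoxy-4-methylbenzene | ClCc1c(OC)cc(OC)c(C)c1OC
A7 | alternative 3 | 1-[3,5-bis[(3-butanoyl-2,4,6-trimethoxy-5-methylphenyl)methyl]-2,4,6-trimethoxyphenyl]butan-1-one | CCCC(=O)c1c(OC)c(C)c(OC)c(Cc2c(OC)c(Cc3c(OC)c(C)c(OC)c(C(=O)CCC)c3OC)c(OC)c(C(=O)CCC)c2OC)c1OC
A8 | alternative 3 | 1,3,5-trimethoxy-2,4-bis[(2,4,6-trimethoxy-3-methylphenyl)methyl]benzene | Cc1c(OC)cc(OC)c(Cc2c(OC)cc(OC)c(Cc3c(OC)cc(OC)c(C)c3OC)c2OC)c1OC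
A9 | alternative 3 | 1,3,5-trimethoxybenzene | COc1cc(OC)cc(OC)c1
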